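## Retrosynthetic overview

1. Numbering: ring A = C1 [C(OH)Me], C2, C3 (CHBr), C4, C5 (CMe2), C6 (spiro). Ring B = C6, C7=C8, C9 (=C12HBr), C10, C11.
2. Feature used: ring B is the formal [4+2] adduct of a diene C6=C7–C8=C9 and a two-carbon unit C10=C11. The exocyclic C9=C12HBr is what is left of a bromoallene C8=C9=C12HBr. C11 lies on the same face of ring A as the C1 oxygen, so an acrylate on that oxygen can deliver C10=C11.
3. Late disconnections: C3–Br by Appel inversion of the C3 alcohol; the tether carbonyl carbon by lactol formation and Rh decarbonylation; C6–C11 and C9–C10 by intramolecular Diels–Alder reaction of the C1 acrylate of the ring-A alkylidene vinyl-bromoallene.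
4. Early disconnections: bromoallene from an (8S)-propargylic sulfonate by anti-SN2' bromocuprate displacement; carbinol from asymmetric alkynylation of a (Z)-enal; Z geometry from a butenolide closed by an acetate aldol on C1-hydroxylated, O-silylated (4R,6R)-actinol.
5. Ring order: ring A is bought. A temporary butenolide (C1, O, C8, C7, C6) is closed in step 5 and opened in step 7. Ring B and the γ-lactone close together in step 14, and the lactone is removed in steps 15 and 16.

Key step: step 14

Assumption: (4R,6R)-actinol is taken as a purchasable enantiopure chiral-pool ketone (an industrial carotenoid intermediate, otherwise made from ketoisophorone by two reductions).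

## Route

Step 1
Reactants: 1 (4R,6R)-4-hydroxy-2,2,6-trimethylcyclohexanone (actinol)
Product: 2 (4R,6R)-4-(tert-butyldimethylsilyloxy)-2,2,6-trimethylcyclohexanone
Conditions: TBSCl, imidazole, DMF, rt
Reagents that add atoms: tert-butyldimethylsilyl chloride CC(C)(C)[Si](C)(C)Cl
Why: Imidazole-promoted silyl ether formation at the only hydroxyl, which touches no stereocentre.

Step 2
Reactants: 2 O-TBS actinol
Product: 3 (4R)-4-(tert-butyldimethylsilyloxy)-2,6,6-trimethyl-1-(trimethylsilyloxy)cyclohex-1-ene
Conditions: TMSOTf, Et3N, CH2Cl2, 0 °C → rt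
Reagents that add atoms: trimethylsilyl triflate C[Si](C)(C)OS(=O)(=O)C(F)(F)F
Why: Soft enolisation with O-silylation can remove only the C1–H because C5 is quaternary, so a single tetrasubstituted enol ether forms and the C1 centre is erased on purpose.

Step 3
Reactants: 3 TMS enol ether
Product: 6 (2S,4S)-4-(tert-butyldimethylsilyloxy)-2-hydroxy-2,6,6-trimethylcyclohexanone (C1 OH cis to C3 OTBS), via silyloxy epoxide 4 (not isolated), via trimethylsilyloxy ketone 5 (not isolated)
Conditions: mCPBA, hexane/CH2Cl2, −15 °C; then citric acid (cat.), MeOH, rt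
Reagents that add atoms: mCPBA OOC(=O)c1cccc(Cl)c1
Why: Rubottom oxidation (epoxidation, silyl shift, methanolysis of the labile tertiary TMS ether beside the secondary TBS ether), in which the half-chair with C3–OTBS equatorial has the pseudoaxial C5 methyl on the opposite face, so the peracid should attack syn to the C3 oxygen and set (1S), with any C1 epimer removed by chromatography.

Step 4
Reactants: 6 hydroxy ketone; 7 acetic anhydride
Product: 8 (2S,4S)-2-acetoxy-4-(tert-butyldimethylsilyloxy)-2,6,6-trimethylcyclohexanone
Conditions: Ac2O, DMAP (cat.), pyridine, 50 °C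
Reagents that add atoms: acetic anhydride CC(=O)OC(C)=O
Why: DMAP-catalysed acylation of a tertiary alcohol, in which the ketone has no α-hydrogen left and so cannot form an enol acetate or epimerise.

Step 5
Reactants: 8 acetoxy ketone
Product: 9 (3aS,6S,7aS)-6-(tert-butyldimethylsilyloxy)-3a-hydroxy-4,4,7a-trimethylhexahydro-1-benzofuran-2(3H)-one (cis-fused)
Conditions: LiHMDS, THF, −78 → −20 °C; AcOH quench
Reagents that add atoms: none
Why: Intramolecular acetate aldol (5-exo-trig), in which the acetate methyl is the only acidic C–H and the tether brings the enolate onto the otherwise inaccessible doubly neopentyl ketone from the face of the C1 oxygen, making C6–C7.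

Step 6
Reactants: 9 hydroxy lactone
Product: 10 (6S,7aS)-6-(tert-butyldimethylsilyloxy)-4,4,7a-trimethyl-5,6,7,7a-tetrahydro-1-benzofuran-2(4H)-one (silyl ether of the 6S,7aS diastereomer of loliolide)
Conditions: SOCl2, pyridine, 0 °C
Reagents that add atoms: none
Why: Chlorosulfite formation and E2 dehydration can run only towards C7, the sole carbon with β-hydrogens, and the ring holds C8 cis to C1, which fixes the later C6=C7 geometry.

Step 7
Reactants: 10 butenolide
Product: 11 (1S,5S,2Z)-5-(tert-butyldimethylsilyloxy)-2-(2-hydroxyethylidene)-1,3,3-trimethylcyclohexan-1-ol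
Conditions: DIBAL-H (3.5 equiv), CH2Cl2, −78 → 0 °C; Rochelle salt
Reagents that add atoms: none
Why: Exhaustive 1,2-reduction of the butenolide carbonyl by DIBAL-H leaves the alkene untouched, so the ring geometry appears as the Z-enediol.

Step 8
Reactants: 11 Z-enediol
Product: 12 primary triethylsilyl ether of 11 (C8 OTES, C1 OH free)
Conditions: TESCl, imidazole, CH2Cl2, 0 °C
Reagents that add atoms: chlorotriethylsilane CC[Si](Cl)(CC)CC
Why: Chemoselective silylation of the primary allylic hydroxyl in the presence of the hindered tertiary one.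

Step 9
Reactants: 12 TES ether; 13 acryloyl chloride
Product: 15 C1 acrylate of 12, via lithium alkoxide 14 (not isolated)
Conditions: n-BuLi, THF, −78 °C; then acryloyl chloride, −78 → −20 °C
Reagents that add atoms: acryloyl chloride C=CC(=O)Cl; n-butyllithium [Li]CCCC (Li only in 14)
Why: O-acylation of a lithium tert-alkoxide with an acid chloride is the dependable esterification of a hindered tertiary alcohol, the low temperature suppresses O-to-O silyl migration, and the C1–O bond is not broken.

Step 10
Reactants: 15 acrylate TES ether
Product: 16 (1S,5S,2Z)-5-(tert-butyldimethylsilyloxy)-1,3,3-trimethyl-2-(2-oxoethylidene)cyclohexyl acrylate (Z-enal)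
Conditions: (COCl)2, DMSO, CH2Cl2, −78 → −30 °C; Et3N
Reagents that add atoms: none
Why: Swern conditions cleave and oxidise a primary TES ether directly while a secondary TBS ether survives, so a free allylic alcohol next to the acrylate, which would invite acyl migration, is never handled.

Step 11
Reactants: 16 Z-enal; 17 trimethylsilylacetylene
Product: 18 (1S,3S,6Z,8S)-C8 carbinol bearing C9≡C12–SiMe3 (C1 acrylate, C3 OTBS)
Conditions: (R,R)-ProPhenol (20 mol %), Ph3P=O (40 mol %), Me2Zn, PhMe, 0 °C
Reagents that add atoms: trimethylsilylacetylene C#C[Si](C)(C)C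
Why: Catalytic asymmetric alkynylation with a dinuclear zinc–ProPhenol catalyst, a reaction made for α,β-unsaturated aldehydes and tolerant of esters, in which the ligand should direct the alkynylzinc to the Re face of C8 and set (8S).

Step 12
Reactants: 18 silyl alkyne
Product: 19 (1S,3S,6Z,8S)-terminal propargylic alcohol
Conditions: TBAF, AcOH, THF, −20 °C
Reagents that add atoms: none
Why: Buffered fluoride protodesilylation of C(sp)–SiMe3 is far faster than cleavage of a secondary TBS ether, and the buffer avoids alkoxide-induced acyl migration.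

Step 13
Reactants: 19 propargylic alcohol
Product: 21 (1S,3S,6Z,aR)-C1 acrylate of the ring-A alkylidene vinyl-bromoallene (C8 cis to C1), via propargylic mesylate 20 (not isolated)
Conditions: Ms2O, Et3N, THF, −78 °C; then LiCuBr2 (LiBr, CuBr), THF, −78 °C → rt
Reagents that add atoms: lithium bromide [Li+].[Br-]; copper(I) bromide [Cu]Br (together LiCuBr2, source of Br); methanesulfonic anhydride CS(=O)(=O)OS(C)(=O)=O (its atoms stay only in 20)
Why: Chloride-free sulfonylation followed by the bromocuprate SN2' displacement of a propargylic sulfonate, known to run anti, puts Br on C12 opposite the leaving group so that (8S) becomes the (aR) axis, while the allylic terminus C6 is fully substituted and closed to attack.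

Step 14
Reactants: 21 acrylate-tethered vinyl-bromoallene
Product: 22 (1S,3S,6R,11S,9E)-tricyclic γ-lactone carrying the complete bromodiene
Conditions: PhMe (5 mM), BHT, base-washed sealed tube, 130 °C
Reagents that add atoms: none
Why: Proposed new method: on heating, the acrylate C10=C11 adds suprafacially and in one step across C6=C7–C8=C9 of the vinylallene (thermal [4π+2π]), so that C6–C11 and C9–C10 form together while the orthogonal C9=C12 π bond stays behind as the exocyclic bromoalkene. The nearest known reactions are Diels–Alder additions of vinylallenes, which give alkylidenecyclohexenes with transfer of the allene axis into alkene geometry, and type-1 intramolecular Diels–Alder reactions of pentadienyl acrylates, but neither has been run with a bromoallene or with a diene terminus that carries two quaternary carbons. Ring B closes as the six-membered cycloadduct ring, and the γ-lactone (C1, O, C=O, C11, C6) closes in the fused mode with the carbonyl exo, the only arrangement open to a three-atom tether standing on the cis (inside) substituent of C6. C6 is set by the tether, which can bring C11 only to the diene face that carries the C1 oxygen, and C11 follows from the exo-tether geometry and is erased in step 16. The step needs face selectivity at the allene: 21 holds Br on the tether face (aR axis), so C10 bonds to C9 syn to Br and bromine ends cis to C10 (9E), against the usual steric preference but without alternative because the other face is out of reach. Reactivity should be helped by the sp carbon C9, which has no inside substituent facing C1, by the lack of any hydrogen on C1 or C5 for a 1,5-shift, and by the tertiary ester, which populates the ester rotamer needed for lactone closure.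

Step 15
Reactants: 22 tricyclic lactone
Product: 23 lactol of 22 (anomeric mixture)
Conditions: DIBAL-H (1.2 equiv), CH2Cl2, −78 °C
Reagents that add atoms: none
Why: Partial reduction of a γ-lactone with DIBAL-H stops at the aluminium hemiacetal at low temperature, and the vinyl bromide and silyl ether are inert.

Step 16
Reactants: 23 lactol
Product: 24 (1S,3S,6S,9E)-spiro bromodiene with free C1 OH and C3 OTBS
Conditions: RhCl(PPh3)3 (1.1 equiv), xylene, 130 °C
Reagents that add atoms: none
Why: Tsuji–Wilkinson decarbonylation, known for cyclic hemiacetals such as aldoses and for hindered aldehydes, in which Rh inserts into the formyl C–H of the open γ-hydroxy aldehyde, extrudes CO and reductively eliminates C11–H, leaving C11H2 and the free C1 hydroxyl.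

Step 17
Reactants: 24 silyl ether
Product: 25 (1S,3S,6S,9E)-C1,C3-cis-diol
Conditions: TBAF, THF, rt
Reagents that add atoms: none
Why: Fluoride cleavage of the secondary TBS ether under conditions that leave the bromodiene and the tertiary alcohol alone.

Step 18
Reactants: 25 diol
Product: 26 target, (1S,3R,6S,9E)
Conditions: CBr4, PPh3, CH2Cl2, 0 °C → rt
Reagents that add atoms: carbon tetrabromide BrC(Br)(Br)Br
Why: Appel reaction, in which only the secondary alcohol gives a displaceable alkoxyphosphonium ion and bromide attacks with inversion (SN2) to give the equatorial (3R) bromide, while the hindered tertiary C1 OH is cis to the leaving group and cannot displace it.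

## Compound list

1 | (4R,6R)-actinol | CC1(C)C[C@H](O)C[C@@H](C)C1=O | starting material
2 | O-TBS actinol | CC1(C)C[C@H](O[Si](C)(C)C(C)(C)C)C[C@@H](C)C1=O | intermediate
3 | TMS enol ether | CC1(C)C[C@H](O[Si](C)(C)C(C)(C)C)CC(C)=C1O[Si](C)(C)C | intermediate
4 | silyloxy epoxide (O syn to C3 O) | CC1(C)C[C@H](O[Si](C)(C)C(C)(C)C)C[C@]2(C)O[C@]12O[Si](C)(C)C | intermediate
5 | trimethylsilyloxy ketone | CC1(C)C[C@H](O[Si](C)(C)C(C)(C)C)C[C@](C)(O[Si](C)(C)C)C1=O | intermediate
6 | (2S,4S)-hydroxy ketone | CC1(C)C[C@H](O[Si](C)(C)C(C)(C)C)C[C@](C)(O)C1=O | intermediate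
7 | acetic anhydride | CC(=O)OC(C)=O | starting material
8 | acetoxy ketone | CC1(C)C[C@H](O[Si](C)(C)C(C)(C)C)C[C@](C)(OC(C)=O)C1=O | intermediate
9 | cis-fused hydroxy lactone | CC1(C)C[C@H](O[Si](C)(C)C(C)(C)C)C[C@]2(C)OC(=O)C[C@]12O | intermediate
10 | (6S,7aS)-butenolide | CC1(C)C[C@H](O[Si](C)(C)C(C)(C)C)C[C@]2(C)OC(=O)C=C12 | intermediate
11 | Z-enediol | OC/C=C1/C(C)(C)C[C@H](O[Si](C)(C)C(C)(C)C)C[C@]1(C)O | intermediate
12 | primary TES ether | CC[Si](CC)(CC)OC/C=C1/C(C)(C)C[C@H](O[Si](C)(C)C(C)(C)C)C[C@]1(C)O | intermediate
13 | acryloyl chloride | C=CC(=O)Cl | starting material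
14 | lithium alkoxide of 12 | CC[Si](CC)(CC)OC/C=C1/C(C)(C)C[C@H](O[Si](C)(C)C(C)(C)C)C[C@]1(C)[O-].[Li+] | intermediate
15 | C1 acrylate, C8 OTES | CC[Si](CC)(CC)OC/C=C1/C(C)(C)C[C@H](O[Si](C)(C)C(C)(C)C)C[C@]1(C)OC(=O)C=C | intermediate
16 | Z-enal acrylate | O=C/C=C1/C(C)(C)C[C@H](O[Si](C)(C)C(C)(C)C)C[C@]1(C)OC(=O)C=C | intermediate
17 | trimethylsilylacetylene | C#C[Si](C)(C)C | starting material
18 | (8S)-carbinol, TMS alkyne | C[Si](C)(C)C#C[C@@H](O)/C=C1/C(C)(C)C[C@H](O[Si](C)(C)C(C)(C)C)C[C@]1(C)OC(=O)C=C | intermediate
19 | (8S)-carbinol, terminal alkyne | C#C[C@@H](O)/C=C1/C(C)(C)C[C@H](O[Si](C)(C)C(C)(C)C)C[C@]1(C)OC(=O)C=C | intermediate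
20 | (8S)-propargylic mesylate | C#C[C@@H](OS(C)(=O)=O)/C=C1/C(C)(C)C[C@H](O[Si](C)(C)C(C)(C)C)C[C@]1(C)OC(=O)C=C | intermediate
21 | (aR)-vinyl-bromoallene acrylate | BrC([H])=[C@]=C([H])/C=C1/C(C)(C)C[C@H](O[Si](C)(C)C(C)(C)C)C[C@]1(C)OC(=O)C=C | intermediate
22 | tricyclic (9E)-bromodiene lactone | CC1(C)C[C@H](O[Si](C)(C)C(C)(C)C)C[C@]2(C)OC(=O)[C@H]3C/C(=C\Br)C=C[C@@]123 | intermediate
23 | lactol | CC1(C)C[C@H](O[Si](C)(C)C(C)(C)C)C[C@]2(C)OC(O)[C@H]3C/C(=C\Br)C=C[C@@]123 | intermediate
24 | spiro bromodiene, C1 OH, C3 OTBS | CC1(C)C[C@H](O[Si](C)(C)C(C)(C)C)C[C@](C)(O)[C@@]12C=C/C(=C/Br)CC2 | intermediate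
25 | C1,C3-cis-diol | CC1(C)C[C@H](O)C[C@](C)(O)[C@@]12C=C/C(=C/Br)CC2 | intermediate
26 | CNP0234157.1 | CC1(C)C[C@@H](Br)C[C@](C)(O)[C@@]12C=C/C(=C/Br)CC2 | target

## Step count and risks

Total step count: 18. Longest linear sequence: 18 steps (1 → 26). Compounds 7, 13 and 17 are bought.

**Step 14 (new method).**
- What may go wrong: the s-cis conformer places the quaternary C1 next to the allene axis, and C6 has to become quaternary between two fully substituted carbons, so the cycloaddition may need a high temperature.
- At that temperature the bromoallene may be lost by 1,3-bromine shift, axis epimerisation or HBr loss. The tertiary allylic ester may ionise or eliminate, and the acrylate may polymerise.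
- Fallback: it sets out from 16 and rejoins at 22. The bromoallene is given up. The tether-directed cycloaddition is run on a thermally robust hydrocarbon diene, the class for which ester-tethered intramolecular Diels–Alder reactions are established, and the CHBr unit is added afterwards by olefination. Wittig methylenation of 16 (Ph3P=CH2, THF, −78 °C) should give the (Z)-dienyl acrylate F1. Heating (o-dichlorobenzene, BHT, 180 °C) should close the same two rings to the cyclohexene lactone F2. C9 is then the only allylic CH2 because C6 is quaternary, so allylic oxidation (CrO3·3,5-dimethylpyrazole, CH2Cl2, −20 °C) should give the enone lactone F3. Bromomethylenation (BrCH2PPh3Br, KOtBu, THF, −78 °C) leads to 22 together with the (9Z)-bromodiene lactone F4, which has to be separated. The alkene geometry is then no longer controlled by chirality transfer.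

**Step 16.**
- What may go wrong: the lactol may offer too little open aldehyde, and insertion at a formyl group next to the spiro centre may be slow.
- Rhodium may instead bind the diene, insert into the vinyl C–Br bond, or move the double bonds through Rh–H species.
- Fallback: it sets out from 22 and rejoins at 25. The tether carbon leaves as CO2 in a radical chain instead of as CO at a metal. Saponification (KOH, aq. THF/MeOH) gives the potassium hydroxy carboxylate F5. Exhaustive silylation of the dried salt (TESOTf, 2,6-lutidine, CH2Cl2, −78 → 0 °C) gives the bis-TES derivative F6. K2CO3 in aq. MeOH cleaves only the silyl ester to the silyloxy acid F7. DCC coupling with N-hydroxypyridine-2-thione gives the thiohydroxamate ester F8. Barton reductive decarboxylation (hν, excess t-BuSH as a fast hydrogen donor, to outrun attack of the C11 radical on the diene) gives the C1 OTES, C3 OTBS spiro bromodiene F9. TBAF then removes both silyl groups to give 25.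

**Step 13.**
- What may go wrong: the mesylate is both allylic and propargylic and may ionise. Bromide may attack C8 directly, and excess cuprate may epimerise the allene axis. Each process erodes the axial purity on which the alkene geometry of step 14 depends.
- Fallback: it sets out from 19 and rejoins at 21. Stereospecific transfer is replaced by a separate-and-recycle scheme. The two allene epimers are diastereomers, so 21 is separated by chromatography from the (aS)-bromoallene epimer F10. F10 is returned to LiCuBr2 in THF, which is known to scramble bromoallene axes, to regenerate the mixture for further separation.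

## Further compounds

F1 | step 14 | (Z)-dienyl acrylate (C9H2 terminus) | C=C/C=C1/C(C)(C)C[C@H](O[Si](C)(C)C(C)(C)C)C[C@]1(C)OC(=O)C=C
F2 | step 14 | cyclohexene lactone (C9H2) | CC1(C)C[C@H](O[Si](C)(C)C(C)(C)C)C[C@]2(C)OC(=O)[C@H]3CCC=C[C@@]123
F3 | step 14 | enone lactone (C9=O) | CC1(C)C[C@H](O[Si](C)(C)C(C)(C)C)C[C@]2(C)OC(=O)[C@H]3CC(=O)C=C[C@@]123
F4 | step 14 | (9Z)-bromodiene lactone | CC1(C)C[C@H](O[Si](C)(C)C(C)(C)C)C[C@]2(C)OC(=O)[C@H]3C/C(=C/Br)C=C[C@@]123
F5 | step 16 | potassium hydroxy carboxylate | CC1(C)C[C@H](O[Si](C)(C)C(C)(C)C)C[C@](C)(O)[C@@]12C=C/C(=C/Br)C[C@@H]2C(=O)[O-].[K+]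
F6 | step 16 | bis-TES derivative (C1 OTES, silyl ester) | CC1(C)C[C@H](O[Si](C)(C)C(C)(C)C)C[C@](C)(O[Si](CC)(CC)CC)[C@@]12C=C/C(=C/Br)C[C@@H]2C(=O)O[Si](CC)(CC)CC
F7 | step 16 | silyloxy acid | CC1(C)C[C@H](O[Si](C)(C)C(C)(C)C)C[C@](C)(O[Si](CC)(CC)CC)[C@@]12C=C/C(=C/Br)C[C@@H]2C(=O)O
F8 | step 16 | thiohydroxamate ester | CC1(C)C[C@H](O[Si](C)(C)C(C)(C)C)C[C@](C)(O[Si](CC)(CC)CC)[C@@]12C=C/C(=C/Br)C[C@@H]2C(=O)ON3C=CC=CC3=S
F9 | step 16 | C1 OTES, C3 OTBS spiro bromodiene | CC1(C)C[C@H](O[Si](C)(C)C(C)(C)C)C[C@](C)(O[Si](CC)(CC)CC)[C@@]12C=C/C(=C/Br)CC2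
F10 | step 13 | (aS)-bromoallene epimer of 21 | BrC([H])=[C@@]=C([H])/C=C1/C(C)(C)C[C@H](O[Si](C)(C)C(C)(C)C)C[C@]1(C)OC(=O)C=C
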